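A fed nucleophile molecule is easy to follow: it stays free until a coupling uses it.

| setting | cedar | oak |
|---|---|---|
| electrophile | 31 mM | 31 mM |
| nucleophile | 25.0 mM (fed, over 50 s) | 50.0 mM (fed, over 50 s) |
| protic impurity | 3.10 mM | 3.10 mM |
| solid base | 62.0 mM | 62.0 mM |
| time | 50 s | 50 s |

    protic impurity + free base → quenched reagent (k1 = 2.41 M⁻¹ s⁻¹)
    nucleophile + acid set free ⇌ protonated nucleophile, settled at all times (K2 = 1.7 × 10⁵ M⁻¹)
    solid base ⇌ free base, rate k3*(cs3 - [free base]) while solid is left; crystals form when [free base] > cs3 (cs3 = 21 mM, k3 = 0.00625 s⁻¹)
    electrophile + nucleophile → acid set free + target (k4 = 0.345 M⁻¹ s⁻¹)
    target ⇌ isomer of the product (K5 = 3.0, k5 = 0.0140 s⁻¹)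
    acid set free + free base ⇌ salt of the base, settled at all times (K6 = 55 M⁻¹)

- part of the electrophile that has reacted at the end, cedar
- part of the electrophile that has reacted at the end, oak
- what raising the concentration of nucleophile from its lowest to its highest value here does to the part of the electrophile that has reacted (changes below 5 percentage points count as none) (it rises / it falls / no change)

- given per volume of solution although it is solid: solid base
- at the start none of the solid base is in solution
- run time (cedar): 50 s

Bench note, reckoned before any result:

1. In the flask: electrophile at 31 mM, protic impurity, solid base, and nucleophile arriving steadily over 50 s.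

2. First fork: each coupling sets acid free, and that acid can bind nucleophile or free base. Their binding constants are 1.7 × 10⁵ M⁻¹ and 55 M⁻¹, so the acid takes a second nucleophile, and each coupling costs two.

3. Second fork: with electrophile held at its charge (pseudo-first-order), a free nucleophile disappears with rate constant 0.0214 s⁻¹, which is two nucleophiles per coupling times the coupling constant times the electrophile charge.

4. Averaging the exponential survival of each molecule over the feed gives the used share, the part of the fed nucleophile no longer free at the end: 38.6%. Its formula holds no nucleophile charge, so cedar and oak share it.

5. Expected at the end: the part of electrophile reacted is the used share times the nucleophile charge, divided by two electrophile charges. That gives 15.6% in cedar and 31.1% in oak.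

6. Not to touch: the steady feed, on which the used share is reckoned, and the solid base, whose free form is outbid for the acid.

The forecast gives 14.8% for cedar and 27.4% for oak, with the verdict "it rises", holding that “each coupling effectively uses up two nucleophiles”. The reckoning above runs higher than the forecast.

The simulation gives 14.6% for cedar and 27.4% for oak: it rises, by 13 percentage points. The forecast stands.

Oak's lead comes from its charge: with the difference in nucleophile charge taken away, oak falls from 27.4% to 14.6%. Nucleophile no longer free comes to 36.2% in cedar and 34.0% in oak, against the reckoned 38.6%.

A neighbour of cedar, charged with 62 mM of nucleophile, should have 38.6% of its electrophile reacted by the used share. The simulation gives 33.0%, with 67% of its electrophile left where the reckoning held it at its charge.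

Its constants are assumed; the flask was simulated.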